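As the chemist running this flask, I have two earlier runs and want the ratio of target to isomer of the product at three times.

| setting | teal | grey | flask |
|---|---|---|---|
| starting material | 0.27 M | 0.60 M | 0.40 M |
| remark | run made earlier | run made earlier |  |
| time |  |  | 1.5 h |

| run | time / min | target / % | isomer of the product / % |
|---|---|---|---|
| teal | 20.0 | 33.9 | 62.9 |
| teal | 40.0 | 26.0 | 72.0 |
| teal | 50.0 | 21.6 | 73.9 |
| teal | 80.0 | 15.2 | 80.1 |
| teal | 90.0 | 12.6 | 81.3 |
| grey | 8.00 | 37.7 | 46.0 |
| grey | 15.0 | 36.7 | 58.7 |
| grey | 25.0 | 31.8 | 65.8 |
| grey | 50.0 | 20.9 | 74.2 |
| grey | 90.0 | 13.4 | 82.1 |

(readings scatter by 0.5 percentage points)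

* ratio of target to isomer of the product at 5.0 s
* ratio of target to isomer of the product at 2.5 min
* ratio of target to isomer of the product at 1.5 h
* which of target and isomer of the product there is more of at 1.5 h



1. At 90.0 min, the target readings of the teal and grey runs differ by 0.8 percentage points, less than 1 point. So I treat percentages as independent of the charge between 0.27 M and 0.60 M, which brackets this flask's 0.40 M.

2. The latest time asked is that last reading time. Pooling both runs gives a ratio of 0.159, so I commit to the isomer of the product leading.

3. At 20.0 min in the teal run, target and isomer already sum to 96.8%. From there to 90.0 min, the target falls with a late half-life of 49.0 min, as read.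

4. Running that decay back to the start gives the target's branching share: 45.0%. If both branches opened together, the early ratio would be 0.817.

5. This is the weak link. At 8.00 min in the grey run, the target stands at 93.9% of its decayed share. The isomer, less what the target has fed it, stands at 74.9% of its share, which is less. So the isomer lags, and I expect early ratios above 0.817, without committing to a figure.

The forecast gives 40 at 5.0 s, 1.9 at 2.5 min and 0.16 at 1.5 h, with isomer of the product ahead. It goes further than I do, holding that “the isomer arrives through an unseen intermediate”.

The flask gives 44.1, 1.70 and 0.155, with isomer of the product ahead at 81.9% against 12.7% of target. The forecast stands.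

    starting material ⇌ other conformer (K = 2.10, k = 0.00750 s⁻¹)
    starting material → target (k = 0.00340 s⁻¹)
    other conformer → isomer of the product (k = 0.00400 s⁻¹)
    target ⇌ isomer of the product (K = 17.0, k = 2.60 × 10⁻⁴ s⁻¹)
    target → over-reaction product (k = 4.00 × 10⁻⁵ s⁻¹)
    starting material + target → side product (k = 9.80 × 10⁻⁵ L mol⁻¹ s⁻¹)

In this flask, the half-life of starting material by the forward step into other conformer alone is 1.5 min at 0.0140 h, far shorter than the 0.699 h relaxation half-life of target and isomer of the product by their step alone. The passing of starting material into target has 99% of its turnover behind it after 0.300 h, and the slow loss of target follows. From 23.5% at 0.750 h, the half-life of 49.0 min carries this flask to 12.4% at 1.5 h. The neighbour flask at 0.24 M lies below the teal charge of 0.27 M; the grey reading of 31.8% at 25.0 min, carried to 1.5 h on the teal half-life of 49.0 min, gives 12.7%, and that neighbour flask holds 12.7%.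

The numbers in the tables were computed from invented constants; noise was put on by code.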